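**Retrosynthetic overview**

1. The target is four six-membered carbocycles in a row, A–CH2–B–CH2–C–CH2–D (A, D: butyrylfilicinic acid rings; B, C: phlorobutyrophenone rings). It is achiral and has a mirror plane through the central CH2, so the A–CH2–B and D–CH2–C bridges are the same bond.
2. Key disconnection (two-directional and biomimetic): both outer CH2–C(aryl) bonds are cut at once. This gives the symmetric B–CH2–C core and two copies of a ring A electrophile, the 6-methylidene triketone (an o-quinone methide equivalent), stored as its Me2N Mannich base. The second capping joins this C13 unit to the three-ring A–B–C intermediate.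
3. Enabling feature: rings B and C of the core each keep exactly one C–H carbon, flanked by two C–OH carbons. The quaternary C4(CH3)2 of ring A forbids aromatisation, so C6 can carry an exocyclic C=CH2 between the C1 and C5 carbonyl groups.
4. The core comes from two phlorobutyrophenones and formaldehyde. Ring A comes from dearomative geminal C-methylation of the same phlorobutyrophenone, then Mannich aminomethylation. Phlorobutyrophenone comes from Friedel–Crafts acylation of phloroglucinol.
5. Ring order: no ring is built. All four rings are phloroglucinol rings, and A and D are made from it by dearomatisation before the coupling.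

Key step: step 5

Assumption: the β-triketone rings are written in the enol tautomer of the target string. All tautomers interconvert freely and the molecule holds no stereocentre, so no stereodescriptor is needed.

**Step 1**
Reactants: 1 phloroglucinol; 2 butanoyl chloride
Product: 3 phlorobutyrophenone [1-(2,4,6-trihydroxyphenyl)butan-1-one]
Conditions: AlCl3 (3.5 equiv), CH2Cl2–PhNO2, 0 °C to 40 °C; then ice/aq. HCl
Reagents that add atoms: none
Why: Friedel–Crafts acylation of the very electron-rich ring of 1 should stop after one acyl group when 2 is the limiting reagent, because the chelated aryl ketone deactivates the ring, and no stereocentre is formed.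

**Step 2**
Reactants: 3 phlorobutyrophenone
Product: 4 butyrylfilicinic acid [2-butanoyl-3,5-dihydroxy-4,4-dimethylcyclohexa-2,5-dien-1-one]
Conditions: NaOMe (3 equiv), MeI (2.1 equiv), MeOH, 0 °C to rt, Ar; then aq. HCl; 4 extracted into aq. NaHCO3 and re-acidified
Reagents that add atoms: iodomethane (two molecules), SMILES CI
Why: In this base-mediated dearomative geminal C-methylation of an acylphloroglucinol phenolate, the ring carbon that bears the first methyl group is the most electron-rich and should take the second, the product rests as a delocalised, poorly nucleophilic enolate that slows a third methylation while MeI is limited, and its much higher acidity allows separation from aromatic methylation products.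

**Step 3**
Reactants: 3 phlorobutyrophenone (two molecules enter the product)
Product: 5 methylenebis(phlorobutyrophenone) [bis(3-butanoyl-2,4,6-trihydroxyphenyl)methane], the B–CH2–C core
Conditions: 37% aq. HCHO (0.33 equiv relative to 3), KOH (1 equiv relative to 3), H2O, 0 °C to rt, Ar; then cold aq. HCl; surplus 3 recovered
Reagents that add atoms: formaldehyde, SMILES C=O
Why: In this base-mediated phenol–formaldehyde condensation (Lederer–Manasse type), two phenolates of 3 are joined through the formaldehyde carbon at one of their two equivalent free ring carbons, and the excess of 3 should keep the remaining C–H carbons of 5 from competing for formaldehyde.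

**Step 4**
Reactants: 4 butyrylfilicinic acid
Product: 6 Mannich base [2-butanoyl-6-[(dimethylamino)methyl]-3,5-dihydroxy-4,4-dimethylcyclohexa-2,5-dien-1-one, an ammonium enolate zwitterion as a solid]
Conditions: CH2(NMe2)2 (1.2 equiv), CH2Cl2, 0 °C to rt; solid collected, used without heating
Reagents that add atoms: N,N,N',N'-tetramethylmethanediamine, SMILES CN(C)CN(C)C
Why: In this Mannich aminomethylation the strongly acidic enol of 4 protonates the aminal, which then passes its Me2N–CH2 unit to C6, the only unsubstituted nucleophilic ring carbon, and the zwitterionic product should separate from CH2Cl2 and so be kept from reacting further.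

**Step 5**
Reactants: 5 methylenebis(phlorobutyrophenone); 6 Mannich base (two molecules enter the product)
Product: 9 methylenebis(norflavaspidic acid BB) = target CNP0110234.0, via methylidene triketone 7 (not isolated), via three-ring adduct 8 (not isolated)
Conditions: 6 (2.1 equiv) added slowly to 5, degassed MeCN, 50–60 °C, Ar; then cold dilute aq. HCl wash
Reagents that add atoms: none
Why: This is a two-directional, biomimetic double Michael (Friedel–Crafts-type) alkylation: zwitterionic 6 loses Me2NH by E1cB elimination to give 7, whose exocyclic CH2 lies between the C1 and C5 carbonyl groups of ring A, the freed amine turns a phenol of 5 into its phenolate, the only C–H carbon of ring B adds to the CH2 of 7 and tautomerises back to the arene to give 8, and the same sequence at the mirror-related C–H carbon of ring C joins a second 7 to 8 and gives 9. The closest known reaction types are the alkylation of acylphloroglucinols by Mannich bases through o-quinone methides and the twofold Michael addition of an acylphloroglucinol to alkylidene β-triketones. No ring is closed and no stereocentre is created, since both new bonds link a CH2 group to an sp2 ring carbon. Site selectivity is built into the substrates, because each aromatic ring of 5 holds one C–H only and 7 holds one electrophilic carbon only, while O-alkylation is reversible and drains into the C-alkylated, rearomatised product. Cross-coupling has to win over self-condensation of 7, which is secured by adding 6 slowly to all of 5 so that 7 always meets an excess of nucleophile. Exchange of the methylene bridges by retro-Michael cleavage needs free base, and this is avoided because every Me2NH set free ends as the ammonium salt of the strongly acidic enol of ring A or ring D in the product, which keeps the medium close to neutral.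

**Compound list**

| No. | Name | SMILES | Role |
|---|---|---|---|
| 1 | phloroglucinol (benzene-1,3,5-triol) | Oc1cc(O)cc(O)c1 | starting material |
| 2 | butanoyl chloride | CCCC(=O)Cl | starting material |
| 3 | phlorobutyrophenone, 1-(2,4,6-trihydroxyphenyl)butan-1-one | CCCC(=O)c1c(O)cc(O)cc1O | intermediate |
| 4 | butyrylfilicinic acid, 2-butanoyl-3,5-dihydroxy-4,4-dimethylcyclohexa-2,5-dien-1-one | CCCC(=O)C1=C(O)C(C)(C)C(O)=CC1=O | intermediate |
| 5 | methylenebis(phlorobutyrophenone), bis(3-butanoyl-2,4,6-trihydroxyphenyl)methane | CCCC(=O)c1c(O)cc(O)c(Cc2c(O)cc(O)c(C(=O)CCC)c2O)c1O | intermediate |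
| 6 | 2-butanoyl-6-[(dimethylamino)methyl]-3,5-dihydroxy-4,4-dimethylcyclohexa-2,5-dien-1-one (drawn neutral) | CCCC(=O)C1=C(O)C(C)(C)C(O)=C(CN(C)C)C1=O | intermediate |
| 7 | 2-butanoyl-3-hydroxy-4,4-dimethyl-6-methylidenecyclohex-2-ene-1,5-dione (formed in the flask in step 5) | CCCC(=O)C1=C(O)C(C)(C)C(=O)C(=C)C1=O | intermediate |
| 8 | three-ring adduct A–CH2–B–CH2–C: 5 carrying one (5-butanoyl-2,4-dihydroxy-3,3-dimethyl-6-oxocyclohexa-1,4-dien-1-yl)methyl group on the free carbon of ring B (formed in the flask in step 5) | CCCC(=O)C1=C(O)C(C)(C)C(O)=C(Cc2c(O)c(Cc3c(O)cc(O)c(C(=O)CCC)c3O)c(O)c(C(=O)CCC)c2O)C1=O | intermediate |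
| 9 | methylenebis(norflavaspidic acid BB), bis{3-butanoyl-5-[(5-butanoyl-2,4-dihydroxy-3,3-dimethyl-6-oxocyclohexa-1,4-dien-1-yl)methyl]-2,4,6-trihydroxyphenyl}methane | CCCC(=O)C1=C(O)C(C)(C)C(O)=C(Cc2c(O)c(Cc3c(O)c(CC4=C(O)C(C)(C)C(O)=C(C(=O)CCC)C4=O)c(O)c(C(=O)CCC)c3O)c(O)c(C(=O)CCC)c2O)C1=O | target |

**Step count**

Total step count: 5.
Longest linear sequence: 4 steps (1 → 3 → 4 → 6 → 9, that is steps 1, 2, 4 and 5). The core branch (steps 1, 3, 5) is shorter.

**Steps most likely to fail**

1. **Step 5.**
   - What may go wrong: stalling after the first capping, self-condensation of the methylidene triketone, and exchange of the methylene bridges by retro-Michael cleavage and re-addition. The last process would level the material to a statistical set of oligomers.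
   - Fallback (the order of the bridges is changed, central bridge last): it sets out from 3 and 6.
   - Slow addition of 6 to a threefold excess of 3 in MeCN at 50–60 °C should give the two-ring compound norflavaspidic acid BB F1, which is freed from surplus 3 by chromatography.
   - The aromatic ring of F1 holds one C–H only. Condensation of two molecules of F1 with 37% aq. HCHO (0.5 equiv) in dilute aq. KOH at 0 °C for a short time, quenched into cold aq. HCl, can therefore only build the central CH2.
   - The fallback comes back to the route at 9.

2. **Step 4.**
   - What may go wrong: premature loss of Me2NH from the zwitterionic Mannich base during its formation or isolation, and capture of the released acceptor by unreacted 4. This would consume the material through symmetric self-coupling.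
   - Fallback (a neutral, crystalline sulfone instead of an amine as the store of the acceptor): it sets out from 4.
   - Compound 4, 37% aq. HCHO and 4-methylbenzenesulfinic acid in EtOH–H2O at rt (Knoevenagel condensation followed by sulfa-Michael addition) should give 2-butanoyl-3,5-dihydroxy-4,4-dimethyl-6-{[(4-methylphenyl)sulfonyl]methyl}cyclohexa-2,5-dien-1-one F2.
   - F2 (2.1 equiv) is then added to 5 and Et3N (one equivalent per F2) in THF at 0 °C to rt. Base-induced loss of the sulfinate brings the fallback back to the route at 7, which is carried on through 8 to 9 in the same flask as in step 5.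

3. **Step 3.**
   - What may go wrong: oligomerisation, because each ring of the product keeps a nucleophilic C–H carbon that can go on reacting with formaldehyde.
   - Fallback (a removable blocking group instead of statistical control): it sets out from 3.
   - Monobromination with N-bromosuccinimide (1.0 equiv, THF, −78 °C to 0 °C) should give 1-(3-bromo-2,4,6-trihydroxyphenyl)butan-1-one F3, which has a single free ring carbon.
   - Condensation with 37% aq. HCHO (0.5 equiv) in dilute aq. KOH at 0 °C can then stop only at bis(3-bromo-5-butanoyl-2,4,6-trihydroxyphenyl)methane F4.
   - Hydrogenolysis of both C–Br bonds (H2, Pd/C, NaOAc, MeOH, rt) brings the fallback back to the route at 5.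

**Further compounds**

F1 | step 5 | norflavaspidic acid BB | CCCC(=O)C1=C(O)C(C)(C)C(O)=C(Cc2c(O)cc(O)c(C(=O)CCC)c2O)C1=O
F2 | step 4 | 2-butanoyl-3,5-dihydroxy-4,4-dimethyl-6-{[(4-methylphenyl)sulfonyl]methyl}cyclohexa-2,5-dien-1-one | CCCC(=O)C1=C(O)C(C)(C)C(O)=C(CS(=O)(=O)c2ccc(C)cc2)C1=O
F3 | step 3 | 1-(3-bromo-2,4,6-trihydroxyphenyl)butan-1-one | CCCC(=O)c1c(O)cc(O)c(Br)c1O
F4 | step 3 | bis(3-bromo-5-butanoyl-2,4,6-trihydroxyphenyl)methane | CCCC(=O)c1c(O)c(Br)c(O)c(Cc2c(O)c(Br)c(O)c(C(=O)CCC)c2O)c1O
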